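The oxolane ring is numbered from its oxygen (O1) so that C5 is the stereocentre written first in the SMILES. The plan cuts the C3–C4 bond of this ring and uses the fact that both C3 and C4 bear a hydroxymethyl group. Precursor 10 is an acyclic bis-benzylic ether that already holds C2 and C5. Its C3 arm is a terminal oxirane (the latent C3–CH2OH), and C4 is the inner carbon of an ethynyl group. Cp2TiCl opens the oxirane to a C3 radical that closes onto the alkyne. This one operation forms C3–C4, the ring and the C3 stereocentre, frees the C3 hydroxymethyl group, and leaves a C4 methylene for hydroboration.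

Key step: step 6

Ligand: Ph-pybox is used as the enantiomer that gives the (S) configuration at C5; a trial of 8 with a simple alcohol settles the sense, and both antipodes are equally available.
Notation: Ar = 3,5-dimethoxy-4-(triisopropylsilyloxy)phenyl. In SMILES the cyclopentadienyl ligands are drawn σ-bound, and the pybox ligand of 9 is left out.

Step 1
Reactants: 1 syringaldehyde
Product: 2 3,5-dimethoxy-4-(triisopropylsilyloxy)benzaldehyde
Conditions: TIPSCl, imidazole, DMF, rt
Reagents that add atoms: triisopropylsilyl chloride, CC(C)[Si](Cl)(C(C)C)C(C)C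
Why: Imidazole-promoted silylation of a phenol; the TIPS ether should survive Grignard reagents, titanium alkoxides, trivalent titanium and boranes and leaves with fluoride, so the end game needs no hydrogenolysis next to the two benzylic C–O bonds of the ring.

Step 2
Reactants: 2 3,5-dimethoxy-4-(triisopropylsilyloxy)benzaldehyde; 3 vinylmagnesium bromide
Product: 4 rac-1-Ar-prop-2-en-1-ol
Conditions: THF, −78 → 0 °C; aq NH4Cl
Reagents that add atoms: none
Why: Grignard 1,2-addition to an aryl aldehyde, in which the racemate is wanted because the next step resolves it.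

Step 3
Reactants: 4 rac-1-Ar-prop-2-en-1-ol
Product: 5 (S)-Ar[(2R)-oxiran-2-yl]methanol (anti epoxy alcohol)
Conditions: Ti(OiPr)4 (0.15 equiv), L-(+)-DIPT (0.18 equiv), tBuOOH (0.45 equiv, decane), 4 Å MS, CH2Cl2, −20 °C
Reagents that add atoms: tert-butyl hydroperoxide, CC(C)(C)OO
Why: Sharpless kinetic resolution, in which L-(+)-DIPT makes the (R)-enantiomer of an aryl vinyl carbinol the fast-reacting one and epoxidises it to the anti epoxy alcohol, so stopping short of half conversion should fix C2 and install the oxirane in one step while the slow (S)-enantiomer of 4 is removed by chromatography.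

Step 4
Reactants: 2 3,5-dimethoxy-4-(triisopropylsilyloxy)benzaldehyde; 6 ethynylmagnesium bromide
Product: 8 rac-tert-butyl 1-Ar-prop-2-yn-1-yl carbonate, via bromomagnesium alkoxide 7 (not isolated)
Conditions: 6 (1.2 equiv), THF, 0 °C; then Boc2O (1.5 equiv), 0 °C → rt; aq NH4Cl
Reagents that add atoms: di-tert-butyl dicarbonate, CC(C)(C)OC(=O)OC(=O)OC(C)(C)C
Why: Grignard 1,2-addition followed by O-acylation of the alkoxide in the same flask, with no stereocontrol needed because C5 is set later from a planar intermediate.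

Step 5
Reactants: 5 (S)-Ar[(2R)-oxiran-2-yl]methanol; 8 rac-tert-butyl 1-Ar-prop-2-yn-1-yl carbonate
Product: 10 (2R)-2-{(S)-Ar[(1S)-1-Ar-prop-2-yn-1-yloxy]methyl}oxirane, via copper allenylidene 9 (not isolated)
Conditions: 8 (1.5 equiv), CuOTf·½C6H6 (10 mol %), Ph-pybox (12 mol %; ligand enantiomer chosen for 10), iPr2NEt (1.2 equiv), THF, −20 → 0 °C, argon
Reagents that add atoms: none
Why: Copper-catalysed asymmetric propargylic etherification, a reaction type shown with secondary aliphatic alcohols as nucleophiles, in which both enantiomers of 8 lose CO2 and tert-butoxide to give the same planar allenylidene 9 and the pybox ligand decides which face of its γ-carbon the hydroxyl group of 5 attacks, so C5 is set as (S) by the catalyst, C2 is carried in unchanged, and any minor enantiomer of 5 ends up in a separable diastereomer.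

Step 6
Reactants: 10 (2R)-2-{(S)-Ar[(1S)-1-Ar-prop-2-yn-1-yloxy]methyl}oxirane
Product: 14 [(2R,3S,5S)-2,5-bis(Ar)-4-methylideneoxolan-3-yl]methanol, via C3 radical 11 (not isolated), via vinyl radical 12 (not isolated), via titanium alkoxide 13 (not isolated)
Conditions: Cp2TiCl2 (2.5 equiv), Zn dust, THF, rt (green Cp2TiCl, decanted from Zn); added dropwise to 10 in THF (0.02 M), rt; sat. aq NaH2PO4
Reagents that add atoms: none
Why: Cp2TiCl, a trivalent titanium single-electron donor, binds the oxirane oxygen and cleaves the C3–O bond homolytically toward the more substituted carbon, which gives the β-titanoxy radical 11 and flattens the former oxirane stereocentre. Radical 11 attacks the inner alkyne carbon C4 in a 5-exo-dig closure that forms C3–C4 and the oxolane ring O1–C2–C3–C4–C5, and the reactive vinyl radical 12 takes a hydrogen atom from THF (or is caught by a second Cp2TiCl and protonated on work-up) to leave alkoxide 13, which the buffer hydrolyses to 14. The closest known reaction type is the titanocene-mediated reductive epoxide opening with radical cyclisation, which is established for epoxy propargyl ethers and gives 3-hydroxymethyl-4-methylene tetrahydrofurans. The one new stereocentre, C3, is controlled by C2: in the chair-like transition state the cis-related aryl groups at C2 and C5 both lie pseudo-equatorial, and the bulky CH2OTiCp2Cl arm avoids the C2 aryl by also lying pseudo-equatorial, which is the 2,3-trans (3S) arrangement. The step needs this 2,3-trans selectivity and needs ring closure to outrun capture of 11 by more titanium, which would end in β-elimination to an alkene; the size of the titanoxy arm next to the C2 aryl secures the first, and the oxygen-containing tether, the unhindered terminal alkyne and slow addition of the reagent to a dilute solution secure the second. C2 and C5 are safe because the medium is neither acidic nor basic and no cation forms at a benzylic carbon.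

Step 7
Reactants: 14 [(2R,3S,5S)-2,5-bis(Ar)-4-methylideneoxolan-3-yl]methanol
Product: 16 [(2R,3S,4S,5S)-2,5-bis(Ar)-4-(hydroxymethyl)oxolan-3-yl]methanol, via bis(9-BBN) adduct 15 (not isolated)
Conditions: 9-BBN (3 equiv), THF, 0 °C → rt; then NaBO3·4H2O, THF–H2O, rt
Reagents that add atoms: sodium perborate, [Na+].[Na+].O[B-]1(O)OO[B-](O)(O)OO1
Why: Hydroboration–oxidation, in which one equivalent of 9-BBN is used up by the free hydroxyl group, boron goes to the terminal carbon and hydrogen reaches C4 from the face away from both aryl groups (the C5 aryl stands directly beside the alkene), so the new CH2OH should end cis to the C5 aryl and trans to the C3 arm (4S), and the mild perborate oxidation spares the aryl silyl ethers.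

Step 8
Reactants: 16 [(2R,3S,4S,5S)-2,5-bis(Ar)-4-(hydroxymethyl)oxolan-3-yl]methanol
Product: 17 [(2R,3S,4S,5S)-2,5-bis(4-hydroxy-3,5-dimethoxyphenyl)-4-(hydroxymethyl)oxolan-3-yl]methanol (target)
Conditions: Bu4NF (2.5 equiv), AcOH (2.5 equiv), THF, 0 °C
Reagents that add atoms: none
Why: Fluoride cleavage of aryl silyl ethers, buffered with acetic acid so that no free phenoxide or acid can epimerise C2 or C5 through a quinone methide, and free of any reductive condition that could cut the ring C–O bonds.

Compound list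
1 | syringaldehyde | COc1cc(C=O)cc(OC)c1O | starting material
2 | 3,5-dimethoxy-4-(triisopropylsilyloxy)benzaldehyde | COc1cc(C=O)cc(OC)c1O[Si](C(C)C)(C(C)C)C(C)C | intermediate
3 | vinylmagnesium bromide | C=C[Mg]Br | starting material
4 | rac-1-Ar-prop-2-en-1-ol | COc1cc(C(O)C=C)cc(OC)c1O[Si](C(C)C)(C(C)C)C(C)C | intermediate
5 | (S)-Ar[(2R)-oxiran-2-yl]methanol | COc1cc([C@H](O)[C@H]2CO2)cc(OC)c1O[Si](C(C)C)(C(C)C)C(C)C | intermediate
6 | ethynylmagnesium bromide | C#C[Mg]Br | starting material
7 | bromomagnesium 1-Ar-prop-2-yn-1-olate (racemic, not isolated) | COc1cc(C(C#C)O[Mg]Br)cc(OC)c1O[Si](C(C)C)(C(C)C)C(C)C | intermediate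
8 | rac-tert-butyl 1-Ar-prop-2-yn-1-yl carbonate | COc1cc(C(C#C)OC(=O)OC(C)(C)C)cc(OC)c1O[Si](C(C)C)(C(C)C)C(C)C | intermediate
9 | copper allenylidene Ar–CH=C=C=Cu(+), pybox ligand omitted (not isolated) | COc1cc(C=C=C=[Cu+])cc(OC)c1O[Si](C(C)C)(C(C)C)C(C)C | intermediate
10 | epoxy propargyl ether, C2 (S), oxirane CH (R), C5 (S); key-step precursor | COc1cc([C@H](C#C)O[C@@H](c2cc(OC)c(O[Si](C(C)C)(C(C)C)C(C)C)c(OC)c2)[C@H]2CO2)cc(OC)c1O[Si](C(C)C)(C(C)C)C(C)C | intermediate
11 | β-titanoxy C3 radical (not isolated) | COc1cc([C@H](C#C)O[C@@H](c2cc(OC)c(O[Si](C(C)C)(C(C)C)C(C)C)c(OC)c2)[CH]CO[Ti](Cl)(C2C=CC=C2)C2C=CC=C2)cc(OC)c1O[Si](C(C)C)(C(C)C)C(C)C | intermediate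
12 | cyclised exocyclic vinyl radical (not isolated) | COc1cc([C@H]2O[C@@H](c3cc(OC)c(O[Si](C(C)C)(C(C)C)C(C)C)c(OC)c3)[C@H](CO[Ti](Cl)(C3C=CC=C3)C3C=CC=C3)C2=[CH])cc(OC)c1O[Si](C(C)C)(C(C)C)C(C)C | intermediate
13 | Cp2Ti(Cl) alkoxide of 14 (not isolated) | COc1cc([C@H]2O[C@@H](c3cc(OC)c(O[Si](C(C)C)(C(C)C)C(C)C)c(OC)c3)[C@H](CO[Ti](Cl)(C3C=CC=C3)C3C=CC=C3)C2=C)cc(OC)c1O[Si](C(C)C)(C(C)C)C(C)C | intermediate
14 | [(2R,3S,5S)-2,5-bis(Ar)-4-methylideneoxolan-3-yl]methanol, 2,5-cis, 2,3-trans; key-step product | COc1cc([C@H]2O[C@@H](c3cc(OC)c(O[Si](C(C)C)(C(C)C)C(C)C)c(OC)c3)[C@H](CO)C2=C)cc(OC)c1O[Si](C(C)C)(C(C)C)C(C)C | intermediate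
15 | C4–CH2–(9-BBN) borane with the C3–CH2O–(9-BBN) borinate (not isolated) | COc1cc([C@H]2O[C@@H](c3cc(OC)c(O[Si](C(C)C)(C(C)C)C(C)C)c(OC)c3)[C@H](COB3C4CCCC3CCC4)[C@H]2CB2C3CCCC2CCC3)cc(OC)c1O[Si](C(C)C)(C(C)C)C(C)C | intermediate
16 | [(2R,3S,4S,5S)-2,5-bis(Ar)-4-(hydroxymethyl)oxolan-3-yl]methanol | COc1cc([C@H]2O[C@@H](c3cc(OC)c(O[Si](C(C)C)(C(C)C)C(C)C)c(OC)c3)[C@H](CO)[C@H]2CO)cc(OC)c1O[Si](C(C)C)(C(C)C)C(C)C | intermediate
17 | [(2R,3S,4S,5S)-2,5-bis(4-hydroxy-3,5-dimethoxyphenyl)-4-(hydroxymethyl)oxolan-3-yl]methanol | COc1cc([C@H]2O[C@@H](c3cc(OC)c(O)c(OC)c3)[C@H](CO)[C@H]2CO)cc(OC)c1O | target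

Total step count: 8.
Longest linear sequence: 7 (steps 1, 2, 3, 5, 6, 7, 8).
Stereocentres: C2 is set in step 3, C5 in step 5, C3 in step 6 and C4 in step 7.

Steps most likely to fail

Step 5.
- **Risk:** The hindered secondary hydroxyl group, made less nucleophilic by the neighbouring oxirane, may capture the allenylidene too slowly. The copper Lewis acid may also open the oxirane. A mismatched pairing of ligand and alcohol may weaken control at C5.
- **Fallback:** The oxirane is put in after the ether bond. The fallback sets out from 4 and 8. Sharpless kinetic resolution of 4 with D-(−)-DIPT and about 0.6 equiv of tBuOOH leaves the (R)-allylic alcohol F1, while the (S)-enantiomer is consumed as the epoxy alcohol ent-5 F2. F1 is a better nucleophile and has nothing acid-labile beside its hydroxyl group. It is coupled with 8 under the CuOTf–pybox catalysis, using the ligand enantiomer that gives the enyne ether F3. mCPBA buffered with NaHCO3 in CH2Cl2 then epoxidises the vinyl group, which reacts faster than the terminal alkyne, without facial control. This gives 10 together with its oxirane epimer F4. The pair is not separated, because step 6 removes that centre, and the fallback comes back to the route at 10.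

Step 6.
- **Risk:** A second Cp2TiCl may capture radical 11 and the titanoxy group may β-eliminate (net deoxygenation) before the ring closes. Zinc chloride may open the oxirane with chloride. The preference for the 2,3-trans arrangement may also be weak.
- **Fallback:** The same C3–C4 bond is formed by palladium instead of a radical. The fallback sets out from 4 and 8 by way of the enyne ether F3, made as described for step 5. Borylative cyclisation of this 1,6-enyne uses Pd(OAc)2 (5 mol %) and B2pin2 in toluene–MeOH at 50 °C. It proceeds by hydropalladation of the alkyne, 5-exo carbopalladation of the vinyl group and boryl transfer, and should give the 2,3-trans pinacol boronate F5. Oxidation with NaBO3·4H2O turns C–B into C–OH, and the fallback comes back to the route at 14.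

Step 7.
- **Risk:** Facial selectivity may be poor, because the C3 arm, enlarged to its borinate, shields the face the reagent must use and competes with the C5 aryl on the other face.
- **Fallback:** The C3 arm is turned from an obstacle into a directing group. The fallback sets out from 14. Ph2PCl and Et3N in CH2Cl2 give the diphenylphosphinite F6. With [Rh(cod)Cl]2 (cat.) and catecholborane in THF, rhodium held by the phosphorus should deliver hydrogen and boron from the face of the C3 arm, which gives the catechol boronate F7. NaBO3·4H2O oxidises both C–B and phosphorus to the hydroxy diphenylphosphinate F8. LiAlH4 in THF at 0 °C then frees the C3 alcohol, and the fallback comes back to the route at 16.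

Further compounds
F1 | step 5 | (R)-1-Ar-prop-2-en-1-ol | COc1cc([C@H](O)C=C)cc(OC)c1O[Si](C(C)C)(C(C)C)C(C)C
F2 | step 5 | (R)-Ar[(2S)-oxiran-2-yl]methanol (ent-5) | COc1cc([C@@H](O)[C@@H]2CO2)cc(OC)c1O[Si](C(C)C)(C(C)C)C(C)C
F3 | step 5 | (R)-1-Ar-allyl (S)-1-Ar-prop-2-ynyl ether (enyne ether) | COc1cc([C@H](C#C)O[C@@H](c2cc(OC)c(O[Si](C(C)C)(C(C)C)C(C)C)c(OC)c2)C=C)cc(OC)c1O[Si](C(C)C)(C(C)C)C(C)C
F4 | step 5 | oxirane epimer of 10, oxirane CH (S) | COc1cc([C@H](C#C)O[C@@H](c2cc(OC)c(O[Si](C(C)C)(C(C)C)C(C)C)c(OC)c2)[C@@H]2CO2)cc(OC)c1O[Si](C(C)C)(C(C)C)C(C)C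
F5 | step 6 | 2,5-cis-2,3-trans-2,5-bis(Ar)-4-methylidene-3-(pinacolatoborylmethyl)oxolane | COc1cc([C@H]2O[C@@H](c3cc(OC)c(O[Si](C(C)C)(C(C)C)C(C)C)c(OC)c3)[C@H](CB3OC(C)(C)C(C)(C)O3)C2=C)cc(OC)c1O[Si](C(C)C)(C(C)C)C(C)C
F6 | step 7 | diphenylphosphinite of 14 | COc1cc([C@H]2O[C@@H](c3cc(OC)c(O[Si](C(C)C)(C(C)C)C(C)C)c(OC)c3)[C@H](COP(c3ccccc3)c3ccccc3)C2=C)cc(OC)c1O[Si](C(C)C)(C(C)C)C(C)C
F7 | step 7 | C4–CH2 catechol boronate bearing the C3 phosphinite | COc1cc([C@H]2O[C@@H](c3cc(OC)c(O[Si](C(C)C)(C(C)C)C(C)C)c(OC)c3)[C@H](COP(c3ccccc3)c3ccccc3)[C@H]2CB2Oc3ccccc3O2)cc(OC)c1O[Si](C(C)C)(C(C)C)C(C)C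
F8 | step 7 | C3-mono(diphenylphosphinate) of 16 | COc1cc([C@H]2O[C@@H](c3cc(OC)c(O[Si](C(C)C)(C(C)C)C(C)C)c(OC)c3)[C@H](COP(=O)(c3ccccc3)c3ccccc3)[C@H]2CO)cc(OC)c1O[Si](C(C)C)(C(C)C)C(C)C
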